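Numbering of the core (bicyclo[2.2.1]heptane): C1 = bridgehead bonded to CMe2, C2H2, C3(=CH2), C4H = second bridgehead, C5H–O, C6H2, C7(CH3) = bridge. Ring A = C1-C2-C3-C4-C7, ring B = C1-C6-C5-C4-C7, ring C = the cyclohexane fused on C1–C7.
Cuts: (a) the acyl–O bond of the caffeate. (b) C1–C2 of ring A, reading C3=CH2 as the proton-loss end of a tertiary C3 cation. (c) C4–C7 of ring B, re-joined as C4–C1, so that ring B shrinks to a cyclobutane C1-C6-C5-C4 spiro to ring C with the charge on C7. (d) The C7 cation is stored as a C7–O–C5 ether (a 2-oxabicyclo[2.1.1]hexane), which is cut by retro-[2+2] to an enone ether and then at the vinyl–O bond.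
Enabling feature: C1 and C7 are adjacent quaternary carbons shared by rings B and C, the C5 oxygen stands 1,3 to C1 on the C7 side (exo), and C3 lies 1,3 to C1 through C4. A C7 cation beside a C1 cyclobutane therefore expands to ring B, passes the charge to C1 (no β-hydrogen on C7 or CMe2) and, through an isopropenyl group on C4, on to C3.
Forward order: ring C is bought (β-cyclocitral). A crossed [2+2] photocycloaddition builds the cyclobutane and the temporary oxa-bridge. One cationic cascade then makes ring B (four to five), ring A and the exocyclic methylene. The caffeate is attached last.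
Stereochemistry: a Sharpless epoxidation fixes the C7–O carbinol centre, and the two-atom tether relays it to C1, C5 and C4 in the photocycloaddition. The suprafacial 1,2-shift returns it to C7, and the C5–O bond is never broken, so the ester ends exo.

Key step: step 8

Assumption: the tetrasubstituted allylic alcohol β-cyclogeraniol follows the usual facial rule of the Sharpless epoxidation, so that D-(−)-diethyl tartrate gives the (1R,6R)-epoxide.

Step 1
Reactants: 1 β-cyclocitral (2,6,6-trimethylcyclohex-1-ene-1-carbaldehyde)
Product: 2 β-cyclogeraniol ((2,6,6-trimethylcyclohex-1-en-1-yl)methanol)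
Conditions: NaBH4, MeOH, 0 °C
Reagents that add atoms: none
Why: Borohydride 1,2-reduction of an enal whose fully substituted β-carbon blocks conjugate attack; no stereocentre is formed.

Step 2
Reactants: 2 β-cyclogeraniol
Product: 3 [(1R,6R)-2,2,6-trimethyl-7-oxabicyclo[4.1.0]heptan-1-yl]methanol
Conditions: Ti(OiPr)4 (10 mol %), D-(−)-diethyl tartrate (12 mol %), tBuOOH, 4 Å MS, CH2Cl2, −20 °C
Reagents that add atoms: tert-butyl hydroperoxide, CC(C)(C)OO
Why: Sharpless asymmetric epoxidation of an allylic alcohol, in which the titanium tartrate complex delivers oxygen to one alkene face; with D-(−)-tartrate both new centres should be R, and this fixes the absolute configuration of the whole route.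

Step 3
Reactants: 3 epoxy alcohol
Product: 4 (1S,6R)-2,2,6-trimethyl-7-oxabicyclo[4.1.0]heptane-1-carbaldehyde
Conditions: (nPr)4N[RuO4] (5 mol %), N-methylmorpholine N-oxide, 4 Å MS, CH2Cl2, rt
Reagents that add atoms: none
Why: Ley–Griffith oxidation of a primary alcohol under neutral conditions that leave the acid-sensitive fully substituted epoxide and both stereocentres untouched (the descriptor at C1 changes only through the priority rules).

Step 4
Reactants: 4 epoxy aldehyde
Product: 6 (R)-1,3,3-trimethyl-2-methylidenecyclohexan-1-ol, via epoxy hydrazone 5 (not isolated)
Conditions: N2H4·H2O, AcOH (cat.), MeOH, 0 °C to rt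
Reagents that add atoms: none
Why: Wharton transposition, in which the epoxy hydrazone fragments with loss of N2 and the aldehyde carbon ends as the exocyclic CH2; the C–O bond at the methyl-bearing carbon is not broken, so that centre keeps its configuration.

Step 5
Reactants: 6 (R)-tertiary allylic alcohol; 7 but-3-yn-2-one
Product: 8 (E)-4-{[(1R)-1,3,3-trimethyl-2-methylidenecyclohexyl]oxy}but-3-en-2-one
Conditions: PMe3 (10 mol %), CH2Cl2, 0 °C to rt
Reagents that add atoms: none
Why: Phosphine-catalysed oxa-Michael addition of an alcohol to an ynone, which works with tertiary alcohols and gives the E β-alkoxy enone; no stereocentre is touched, and staying at or below room temperature keeps the allyl vinyl ether from Claisen rearrangement.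

Step 6
Reactants: 8 enone ether
Product: 9 acetyl photoadduct: a 2-oxabicyclo[2.1.1]hexane (C1H bridgehead, O2, C3 quaternary with CH3, C4 quaternary bridgehead, C5H, C6H2) with ring C (C3–CH2CH2CH2–CMe2–C4) fused on C3–C4. The acetyl group on C5 is anti to the O2–C3 bridge, the ring C CH2 on C3 lies on the C5 side and the CH3 on the C6 side.
Conditions: hν (medium-pressure Hg lamp, Pyrex filter, λ > 290 nm), MeCN–acetone 9:1, 5 mM, degassed, 0 °C
Reagents that add atoms: none
Why: Intramolecular enone–alkene [2+2] photocycloaddition of a 3-oxa-1,5-diene, a substrate class that closes crossed under the rule of five (first bond from the O-bearing enone carbon to the terminal CH2, five-membered ring) to 2-oxabicyclo[2.1.1]hexanes; the two-atom O–C tether lets the enone reach only the alkene face syn to the carbinol oxygen, so the carbinol centre sets both bridgeheads and places the acetyl-bearing bridge on the side of the ring C CH2, while the acetyl group takes the position anti to the O–C bridge, which is the less crowded one and, through enolisation, also the equilibrium position.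

Step 7
Reactants: 9 acetyl photoadduct
Product: 10 isopropenyl ether: compound 9 with the acetyl group replaced by prop-1-en-2-yl, all stereocentres as in 9
Conditions: Ph3PCH3Br, KOtBu, THF, 0 °C to rt
Reagents that add atoms: methyltriphenylphosphonium bromide, C[P+](c1ccccc1)(c1ccccc1)c1ccccc1.[Br-]
Why: Wittig methylenation of an unhindered methyl ketone; the α-centre already holds its more stable configuration, and β-elimination of the bridge oxygen would need a strained cyclobutene, so nothing should be scrambled.

Step 8
Reactants: 10 isopropenyl ether
Product: 12 tricyclic exo-alcohol (the target skeleton with a free C5–OH syn to C7), via trifluoroacetate 11 (not isolated)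
Conditions: CF3C(O)OSO2CF3 (1.1 equiv), 2,6-di-tert-butyl-4-methylpyridine (1.5 equiv), CH2Cl2, −78 to −40 °C; aq. NaHCO3 work-up; crude ester: K2CO3 (cat.), MeOH, 0 °C
Reagents that add atoms: none
Why: Proposed new method: the acyl triflate acylates the strained bridging oxygen, the tertiary C–O bond ionises, the allylic cyclobutane CH shifts from the spiro carbon to the cationic methyl-bearing carbon (four-membered ring to ring B with release of ring strain), the isopropenyl CH2 adds to the tertiary cation left at the former spiro carbon, and the hindered pyridine takes a methyl proton from the resulting tertiary norbornyl cation to leave the exocyclic methylene. The closest known reaction types are the cleavage of ethers by trifluoroacetyl triflate, the acid-induced cyclobutylcarbinyl-to-cyclopentyl expansion of [2+2] photoadducts and cation–olefin cyclisation; what is new is their combination on a 2-oxabicyclo[2.1.1]hexane. Ring B forms by a 1,2-alkyl shift (ring expansion by one carbon) and ring A by a 5-endo-trig cation–olefin closure across the 1,3-positions of ring B. The migrating CH keeps its configuration and enters the lobe of the cation that the oxygen has just left, which sets C7, and the isopropenyl group, held anti to the former bridge, can reach only the lobe vacated by the migrating carbon, which sets C1; the C5–O bond is never broken, so the oxygen ends exo. The step needs migration of the CH(isopropenyl) carbon and not of the cyclobutane CH2 or the CMe2 carbon: ring C lets the empty orbital turn only towards the cyclobutane bond gauche to its CH2, that carbon is also the allylic and more substituted one, and only a cyclobutane bond shift releases ring strain. The trifluoroacetyl group is chosen because a free or metal-bound alkoxide at C5 could push a Grob-type (retro-Prins) cleavage of the final cation and an ordinary ester could bridge to the C1 cation, while the C1 cation itself cannot eliminate towards either quaternary neighbour.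

Step 9
Reactants: 13 caffeic acid ((E)-3-(3,4-dihydroxyphenyl)prop-2-enoic acid)
Product: 15 (E)-3-[3,4-bis(tert-butyldimethylsilyloxy)phenyl]prop-2-enoic acid, via tris-silyl derivative 14 (not isolated)
Conditions: TBSCl (3.3 equiv), imidazole, DMF, rt; then THF–H2O–AcOH, rt
Reagents that add atoms: tert-butyldimethylsilyl chloride, CC(C)(C)[Si](C)(C)Cl
Why: Exhaustive silylation followed by selective hydrolysis of the silyl ester, which is far more labile to mild aqueous acid than the two aryl silyl ethers; the E alkene is untouched.

Step 10
Reactants: 12 tricyclic exo-alcohol; 15 bis-silyl caffeic acid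
Product: 16 bis(tert-butyldimethylsilyl) ether of the target
Conditions: DCC, DMAP (cat.), CH2Cl2, 0 °C to rt
Reagents that add atoms: none
Why: Steglich esterification, which acylates hindered isoborneol-type secondary alcohols through the acylpyridinium ion with retention at C5 because only the O–H bond reacts.

Step 11
Reactants: 16 bis-silyl ether
Product: 17 target caffeate CNP0308742.2
Conditions: Bu4NF, AcOH, THF, 0 °C
Reagents that add atoms: none
Why: Buffered fluoride cleavage of aryl silyl ethers, fast at 0 °C and harmless to the hindered cinnamate ester, the exocyclic methylene and all four stereocentres.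

Compound list
1 | β-cyclocitral | CC1=C(C=O)C(C)(C)CCC1 | starting material
2 | β-cyclogeraniol | CC1=C(CO)C(C)(C)CCC1 | intermediate
3 | [(1R,6R)-2,2,6-trimethyl-7-oxabicyclo[4.1.0]heptan-1-yl]methanol | C[C@@]12CCCC(C)(C)[C@]1(CO)O2 | intermediate
4 | (1S,6R)-2,2,6-trimethyl-7-oxabicyclo[4.1.0]heptane-1-carbaldehyde | C[C@@]12CCCC(C)(C)[C@]1(C=O)O2 | intermediate
5 | (E)-hydrazone of 4 | C[C@@]12CCCC(C)(C)[C@]1(/C=N/N)O2 | intermediate
6 | (R)-1,3,3-trimethyl-2-methylidenecyclohexan-1-ol | C[C@@]1(O)CCCC(C)(C)C1=C | intermediate
7 | but-3-yn-2-one | CC(=O)C#C | starting material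
8 | (E)-4-{[(1R)-1,3,3-trimethyl-2-methylidenecyclohexyl]oxy}but-3-en-2-one | C[C@@]1(O/C=C/C(C)=O)CCCC(C)(C)C1=C | intermediate
9 | acetyl photoadduct (ring C-fused 5-acetyl-2-oxabicyclo[2.1.1]hexane, acetyl anti to the O–C bridge) | CC(=O)[C@H]1[C@H]2C[C@]1(C(C)(C)CCC3)[C@]3(C)O2 | intermediate
10 | isopropenyl ether (ring C-fused 5-(prop-1-en-2-yl)-2-oxabicyclo[2.1.1]hexane) | C=C(C)[C@H]1[C@H]2C[C@]1(C(C)(C)CCC3)[C@]3(C)O2 | intermediate
11 | exo-trifluoroacetate of 12 | C=C1C[C@]23C[C@@H](OC(=O)C(F)(F)F)[C@H]1[C@]2(C)CCCC3(C)C | intermediate
12 | tricyclic exo-alcohol (target skeleton, free C5–OH) | C=C1C[C@]23C[C@@H](O)[C@H]1[C@]2(C)CCCC3(C)C | intermediate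
13 | caffeic acid | O=C(O)/C=C/c1ccc(O)c(O)c1 | starting material
14 | tert-butyldimethylsilyl (E)-3-[3,4-bis(tert-butyldimethylsilyloxy)phenyl]prop-2-enoate | CC(C)(C)[Si](C)(C)OC(=O)/C=C/c1ccc(O[Si](C)(C)C(C)(C)C)c(O[Si](C)(C)C(C)(C)C)c1 | intermediate
15 | (E)-3-[3,4-bis(tert-butyldimethylsilyloxy)phenyl]prop-2-enoic acid | O=C(O)/C=C/c1ccc(O[Si](C)(C)C(C)(C)C)c(O[Si](C)(C)C(C)(C)C)c1 | intermediate
16 | bis(tert-butyldimethylsilyl) ether of the target | C=C1C[C@]23C[C@@H](OC(=O)/C=C/c4ccc(O[Si](C)(C)C(C)(C)C)c(O[Si](C)(C)C(C)(C)C)c4)[C@H]1[C@]2(C)CCCC3(C)C | intermediate
17 | target caffeate CNP0308742.2 | C=C1C[C@]23C[C@@H](OC(=O)/C=C/c4ccc(O)c(O)c4)[C@H]1[C@]2(C)CCCC3(C)C | target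

Total step count: 11. Longest linear sequence: 10 (steps 1 to 8, 10 and 11).

Steps most likely to fail

Step 8. The cation may leave the planned path in three ways. The ring C bond that lies antiperiplanar to the departing oxygen may shift. A methyl group may move from CMe2 into the C1 cation before the alkene closes. The acyl triflate may acylate the isopropenyl group at carbon.
Fallback, from 10 back to 11: flash vacuum thermolysis of 10 should break the weak bond between the quaternary cyclobutane carbon and the allylic CH. It should then re-join the quaternary carbon to the isopropenyl CH2 (vinylcyclobutane-to-cyclohexene rearrangement). This gives the ring-enlarged bridged ether F1. Acylative opening of F1 with the same acyl triflate and base then needs only a Markovnikov cation–olefin closure of the tertiary C7 cation onto the trisubstituted ring alkene, which is the laboratory form of the terpinyl-to-bornyl closure. That path never places charge next to CMe2, and it leads to 11.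

Step 6. The 1,4-diradical may revert or disproportionate instead of closing onto a carbon flanked by two quaternary centres. E/Z isomerisation wastes light, and the product ketone may suffer secondary α-cleavage.
Fallback, from 8 back to 10: Wittig methylenation is done first and gives the dienyl ether F2. Its diene is then excited by visible-light triplet energy transfer ([Ir(dF(CF3)ppy)2(dtbbpy)]PF6, blue LED, MeCN), a known way to run [2+2] cycloadditions of 1,3-dienes. The crossed adduct is 10 itself, which carries no carbonyl chromophore and cannot be photolysed further.

Step 4. The hydrazone may add to the epoxide or form the azine instead of fragmenting, and the alkenyl diazene may decompose along radical side paths.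
Fallback, from 3 back to 6: iodination of 3 (PPh3, I2, imidazole, toluene) gives the epoxy iodide F3. Zinc dust in refluxing ethanol then brings about the reductive elimination that opens the epoxide towards the CH2 group. This again leaves the C–O bond at the methyl-bearing carbon intact and gives 6.

Further compounds
F1 | step 8 | ring-enlarged bridged ether (3,7-dimethyl-6-oxabicyclo[3.2.1]oct-3-ene with ring C fused on C1–C7) | CC1=C[C@H]2C[C@]3(C1)C(C)(C)CCC[C@@]3(C)O2
F2 | step 6 | dienyl ether, (1R)-1,3,3-trimethyl-1-{[(1E)-3-methylbuta-1,3-dien-1-yl]oxy}-2-methylidenecyclohexane | C[C@@]1(O/C=C/C(C)=C)CCCC(C)(C)C1=C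
F3 | step 4 | epoxy iodide, 1-(iodomethyl)-2,2,6-trimethyl-7-oxabicyclo[4.1.0]heptane with the ring configuration of 3 | C[C@@]12CCCC(C)(C)[C@]1(CI)O2
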